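**Retrosynthetic overview**
1. Numbering of the target as a 6-oxabicyclo[3.2.1]octane-7,8-dione: C1 (prenyl bridgehead), C2H2, C3H(prenyl), C4Me2, C5 (acyl bridgehead), O6, C7 (lactone C=O), C8 (ketone). The last disconnection cuts C4–C5 and C3–CH2(prenyl) together. This retro prenylation–cyclisation leads to a monocyclic 5-acyl-3,3-diprenylfuran-2,4-dione and dimethylallyl diphosphate.
2. Enabling feature: C1 carries one intact prenyl group. The bridge C2–C3–C4Me2 is a second prenyl group on the same carbon, alkylated at its C2' (= C3) and closed at its C3' (= C4). C1 is therefore a hidden, prochiral gem-diprenyl carbon. C5 is the α-carbon shared by the C8 ketone and the exocyclic acyl group inside the five-membered ring C5–O6–C7–C1–C8, so it is an enolate nucleophile.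
3. The furan-2,4-dione ring is opened by a retro-Dieckmann cut at C8–C5, giving a mixed methyl / (3R)-3-methyl-2-oxopentyl 2,2-diprenylmalonate.
4. That ester comes from monomethyl 2,2-diprenylmalonate (dimethyl malonate plus prenyl bromide) and (3R)-1-chloro-3-methylpentan-2-one. The latter is made from (R)-2-methylbutanoic acid, the source of the side-chain stereocentre.
5. Order of ring formation: γ-lactone (furandione) ring first (step 6), cyclohexanone ring C1–C2–C3–C4–C5–C8 last (step 7).

Key step: step 7

Assumption: (R)-2-methylbutanoic acid and dimethylallyl diphosphate triammonium salt are taken as catalogue items. Compound 12 is drawn as its C4 enol, in which C5 is not a fixed stereocentre.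

**Step 1**
Reactants: 1 dimethyl malonate; 2 prenyl bromide (1-bromo-3-methylbut-2-ene, 2.2 equiv)
Product: 4 dimethyl 2,2-bis(3-methylbut-2-en-1-yl)propanedioate, via monoprenyl malonate 3 (not isolated)
Conditions: NaH (2.3 equiv), THF–DMF, 0 °C to rt
Reagents that add atoms: none
Why: Double malonic ester alkylation (SN2 on a primary allylic bromide), in which the second alkylation of 3 is as easy as the first and no stereocentre arises because both new groups are the same.

**Step 2**
Reactants: 4 dimethyl 2,2-bis(3-methylbut-2-en-1-yl)propanedioate
Product: 5 2-(methoxycarbonyl)-5-methyl-2-(3-methylbut-2-en-1-yl)hex-4-enoic acid (monomethyl 2,2-diprenylmalonate)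
Conditions: KOH (1.05 equiv), MeOH, rt to 40 °C; then 1 M HCl, 0 °C
Reagents that add atoms: potassium hydroxide [K+].[OH-]
Why: Mono-saponification (BAc2) of a dialkylmalonate, which should stop after the first ester because the carboxylate formed shields the neighbouring hindered ester from hydroxide, and the quaternary carbon stays non-stereogenic.

**Step 3**
Reactants: 6 (R)-2-methylbutanoic acid
Product: 8 (2R)-N-methoxy-N,2-dimethylbutanamide, via acylimidazole 7 (not isolated)
Conditions: CDI, CH2Cl2, rt; then MeNH(OMe)·HCl, rt
Reagents that add atoms: N,O-dimethylhydroxylamine hydrochloride CNOC.Cl; 1,1'-carbonyldiimidazole O=C(n1ccnc1)n1ccnc1 (imidazol-1-yl group of 7 only)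
Why: Weinreb amide formation through an acylimidazole, an activation without strong base or ketene formation, so the α-stereocentre should be kept.

**Step 4**
Reactants: 8 (2R)-N-methoxy-N,2-dimethylbutanamide
Product: 10 (3R)-1-chloro-3-methylpentan-2-one, via lithium carbinolamine adduct 9 (not isolated)
Conditions: ICH2Cl (1.5 equiv), MeLi·LiBr (1.4 equiv), THF, −78 °C; then sat. aq NH4Cl
Reagents that add atoms: chloroiodomethane ClCI; methyllithium [Li]C (lithium of 9 only)
Why: Carbenoid homologation of a Weinreb amide, in which chloromethyllithium adds once, the chelated adduct 9 lasts until the quench and so prevents a second addition, and at −78 °C the α-stereocentre should not be deprotonated.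

**Step 5**
Reactants: 5 monomethyl 2,2-diprenylmalonate; 10 (3R)-1-chloro-3-methylpentan-2-one
Product: 11 1-methyl 3-[(3R)-3-methyl-2-oxopentyl] 2,2-bis(3-methylbut-2-en-1-yl)propanedioate
Conditions: Cs2CO3 (0.55 equiv), DMF, rt
Reagents that add atoms: none
Why: SN2 O-alkylation of a caesium carboxylate by an α-chloroketone, which bypasses acyl activation of the hindered acid and runs in a medium too weakly basic to enolise the ketone towards its stereocentre.

**Step 6**
Reactants: 11 1-methyl 3-[(3R)-3-methyl-2-oxopentyl] 2,2-bis(3-methylbut-2-en-1-yl)propanedioate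
Product: 12 4-hydroxy-5-[(2R)-2-methylbutanoyl]-3,3-bis(3-methylbut-2-en-1-yl)furan-2(3H)-one (enol form of the 5-acylfuran-2,4-dione)
Conditions: LiHMDS (2.1 equiv), THF, −78 to 0 °C; then 1 M HCl
Reagents that add atoms: none
Why: Dieckmann-type intramolecular Claisen condensation (5-(enolexo)-exo-trig), in which the more acidic and less hindered O–CH2–C(=O) position is deprotonated, the gem-diprenyl (Thorpe–Ingold) effect helps the attack on the methyl ester, and immediate deprotonation of the β-diketone formed drives the closure and protects the side-chain stereocentre.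

**Step 7**
Reactants: 12 4-hydroxy-5-[(2R)-2-methylbutanoyl]-3,3-bis(3-methylbut-2-en-1-yl)furan-2(3H)-one; 13 dimethylallyl diphosphate triammonium salt (DMAPP, 2 equiv)
Product: 15 (1S,3S,5S)-4,4-dimethyl-5-[(2R)-2-methylbutanoyl]-1,3-bis(3-methylbut-2-en-1-yl)-6-oxabicyclo[3.2.1]octane-7,8-dione (CNP0306710.1), via tertiary cation 14 (not isolated)
Conditions: ring-forming UbiA-type aromatic prenyltransferase (recombinant, yeast microsomes), MgCl2, HEPES buffer pH 7.5, 5% DMSO, 30 °C
Reagents that add atoms: none
Why: Proposed new method: the enzyme-bound Mg2+–diphosphate of 13 ionises to a dimethylallyl cation, the C2'=C3' bond of the pro-S prenyl group on C3 of the enolate of 12 attacks its CH2 terminus with C2' (Markovnikov), and the tertiary cation 14 thus placed at C3' is captured by the enolate carbon C5, so that two C–C bonds, the carbocycle, the vicinal quaternary pair C4/C5 and three stereocentres should arise in one operation and the product is the target itself. The closest known reaction type is the prenylation–cyclisation by which membrane-bound UbiA-type prenyltransferases of the polyprenylated acylphloroglucinol pathway turn gem-diprenylated acylphloroglucinols into type A bicyclo[3.3.1]nonane-2,4,9-triones, with the iodonium- or selenium-induced carbocyclisation of the same gem-diprenyl β-dicarbonyl motif as its abiotic counterpart; new is the substrate class, a furan-2,4-dione in which O1–C2(=O) stands for the C(OH)=C(prenyl)–C(=O) arc of the natural acceptor while the acyl-enolate, the gem-diprenyl carbon and its two flanking carbonyl groups are kept, so that screening of homologues or active-site variants is part of the proposal. The cyclohexanone ring closes 6-endo-trig with respect to the prenyl C=C and 6-(enolendo) with respect to the C4=C5 enolate, through a chair. C1 of 15 is fixed by the choice of the enzyme pocket between the two diastereotopic prenyl groups, C3 by anti addition of the cation (Si face of C2') and of C5 across the alkene in that chair, which leaves the new prenyl group equatorial and anti to the lactone bridge, and C5 follows from C1 because the three-carbon bridge can reach only the face of the planar enolate on which it stands; the sense of all three centres is that of the natural type A series built by this enzyme class, and the side-chain centre is not touched. The step needs the alkene and not the enolate as first nucleophile, C5 and not O4 as second nucleophile, and one transfer only: hydrogen-bond anchoring of the enolate through O4 and the acyl oxygen should mask both oxygen atoms and hold C5 away from the donor, the five-membered ring keeps C5 within bonding distance of C3' on the face of the attacked prenyl group, and 15 has neither an acidic hydrogen nor an enolate left, so it should leave the active site as a neutral non-substrate.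

**Compound list**
1 | dimethyl malonate | COC(=O)CC(=O)OC | starting material
2 | prenyl bromide (1-bromo-3-methylbut-2-ene) | CC(C)=CCBr | starting material
3 | dimethyl 2-(3-methylbut-2-en-1-yl)propanedioate (not isolated) | COC(=O)C(CC=C(C)C)C(=O)OC | intermediate
4 | dimethyl 2,2-bis(3-methylbut-2-en-1-yl)propanedioate | COC(=O)C(CC=C(C)C)(CC=C(C)C)C(=O)OC | intermediate
5 | 2-(methoxycarbonyl)-5-methyl-2-(3-methylbut-2-en-1-yl)hex-4-enoic acid | COC(=O)C(CC=C(C)C)(CC=C(C)C)C(=O)O | intermediate
6 | (R)-2-methylbutanoic acid | CC[C@@H](C)C(=O)O | starting material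
7 | (2R)-1-(imidazol-1-yl)-2-methylbutan-1-one (not isolated) | CC[C@@H](C)C(=O)n1ccnc1 | intermediate
8 | (2R)-N-methoxy-N,2-dimethylbutanamide | CC[C@@H](C)C(=O)N(C)OC | intermediate
9 | lithium (3R)-1-chloro-2-[methoxy(methyl)amino]-3-methylpentan-2-olate, both epimers at C2, of no consequence (not isolated) | CC[C@@H](C)C([O-])(CCl)N(C)OC.[Li+] | intermediate
10 | (3R)-1-chloro-3-methylpentan-2-one | CC[C@@H](C)C(=O)CCl | intermediate
11 | 1-methyl 3-[(3R)-3-methyl-2-oxopentyl] 2,2-bis(3-methylbut-2-en-1-yl)propanedioate | CC[C@@H](C)C(=O)COC(=O)C(CC=C(C)C)(CC=C(C)C)C(=O)OC | intermediate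
12 | 4-hydroxy-5-[(2R)-2-methylbutanoyl]-3,3-bis(3-methylbut-2-en-1-yl)furan-2(3H)-one (C3 prochiral) | CC[C@@H](C)C(=O)C1=C(O)C(CC=C(C)C)(CC=C(C)C)C(=O)O1 | intermediate
13 | dimethylallyl diphosphate triammonium salt | CC(C)=CCOP(=O)([O-])OP(=O)([O-])[O-].[NH4+].[NH4+].[NH4+] | starting material
14 | enzyme-bound zwitterion: C4 enolate of the furanone whose pro-S prenyl group has become a CH2–CH(prenyl)–C(+)Me2 chain; furanone C3 and chain CH configured as C1 and C3 of 15 (not isolated) | CC[C@@H](C)C(=O)C1=C([O-])[C@](CC=C(C)C)(C[C@H](CC=C(C)C)[C+](C)C)C(=O)O1 | intermediate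
15 | (1S,3S,5S)-4,4-dimethyl-5-[(2R)-2-methylbutanoyl]-1,3-bis(3-methylbut-2-en-1-yl)-6-oxabicyclo[3.2.1]octane-7,8-dione | CC[C@@H](C)C(=O)[C@@]12OC(=O)[C@@](CC=C(C)C)(C[C@H](CC=C(C)C)C1(C)C)C2=O | target

**Step count**
- Total step count: 7.
- Longest linear sequence: 5 steps (6 → 8 → 10 → 11 → 12 → 15, steps 3 to 7).
- The malonate branch (steps 1, 2, then 5 to 7) is equally long.

**Steps most likely to fail**

First, step 7 (the labelled step).
- What may go wrong: the oxa-analogue may not bind productively, so that there is no turnover. The dimethylallyl cation may be transferred to C5 or O4 of the enolate instead of to the alkene. The enol lactone may slowly hydrolyse in the buffer.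
- Fallback: it uses known chemistry, sets out from 12 and comes back at 15.
- Compound 12 would be treated with I2, KI and KHCO3 in THF–H2O. This iodonium-induced carbocyclisation is known for gem-diprenylated β-dicarbonyl systems and proceeds by anti addition through the same chair.
- It should give the equatorial iodide (1S,3S,5S)-3-iodo-4,4-dimethyl-5-[(2R)-2-methylbutanoyl]-1-(3-methylbut-2-en-1-yl)-6-oxabicyclo[3.2.1]octane-7,8-dione F1 together with its core-inverted isomer (1R,3R,5R)-3-iodo-4,4-dimethyl-5-[(2R)-2-methylbutanoyl]-1-(3-methylbut-2-en-1-yl)-6-oxabicyclo[3.2.1]octane-7,8-dione F2.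
- Because of the (R) side chain the two are diastereomers and would be separated by chromatography.
- Keck radical allylation of F1 (allyltributylstannane, AIBN, benzene, 80 °C) should deliver the allyl group from the equatorial direction, anti to the lactone bridge. The product is (1S,3S,5S)-4,4-dimethyl-5-[(2R)-2-methylbutanoyl]-1-(3-methylbut-2-en-1-yl)-3-(prop-2-en-1-yl)-6-oxabicyclo[3.2.1]octane-7,8-dione F3.
- Cross metathesis of F3 with 2-methylbut-2-ene (Grubbs II catalyst, CH2Cl2, 40 °C) would then give 15.

Second, step 6.
- What may go wrong: deprotonation may occur at the side-chain α-position, followed by O-to-C acyl migration and loss of configuration. The liberated methoxide may open the product by retro-Claisen cleavage.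
- Fallback: the lactone ring is bought instead of made, and the C5–acyl bond is formed instead of the ring bond. It sets out from 2 and 7 and comes back at 12.
- Commercial tetronic acid (O=C1COC(=O)C1) would be C,C-dialkylated with 2 (2.2 equiv, aq KOH, rt) to 3,3-bis(3-methylbut-2-en-1-yl)furan-2,4(3H,5H)-dione F4.
- Its C5 lithium enolate (LiHMDS, 2 equiv, THF, −78 °C) would be C-acylated with acylimidazole 7, made from 6 as in step 3, to give 12 after acidic work-up.

Third, step 4.
- What may go wrong: the carbenoid may decompose before it adds, the volatile product may be lost on isolation, and partial epimerisation may occur during the quench.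
- Fallback: a diazoketone route that sets out from 6 and comes back at 11.
- Compound 6 would be converted with oxalyl chloride (cat. DMF, CH2Cl2) into (2R)-2-methylbutanoyl chloride F5.
- Diazomethane (Et2O, 0 °C) would then give (3R)-1-diazo-3-methylpentan-2-one F6.
- 48% HBr (Et2O, 0 °C) would give (3R)-1-bromo-3-methylpentan-2-one F7.
- F7 would alkylate the caesium salt of 5 in DMF to give 11.

**Further compounds**
F1 | step 7 | (1S,3S,5S)-3-iodo-4,4-dimethyl-5-[(2R)-2-methylbutanoyl]-1-(3-methylbut-2-en-1-yl)-6-oxabicyclo[3.2.1]octane-7,8-dione | CC[C@@H](C)C(=O)[C@@]12OC(=O)[C@@](CC=C(C)C)(C[C@H](I)C1(C)C)C2=O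
F2 | step 7 | (1R,3R,5R)-3-iodo-4,4-dimethyl-5-[(2R)-2-methylbutanoyl]-1-(3-methylbut-2-en-1-yl)-6-oxabicyclo[3.2.1]octane-7,8-dione | CC[C@@H](C)C(=O)[C@]12OC(=O)[C@](CC=C(C)C)(C[C@@H](I)C1(C)C)C2=O
F3 | step 7 | (1S,3S,5S)-4,4-dimethyl-5-[(2R)-2-methylbutanoyl]-1-(3-methylbut-2-en-1-yl)-3-(prop-2-en-1-yl)-6-oxabicyclo[3.2.1]octane-7,8-dione | CC[C@@H](C)C(=O)[C@@]12OC(=O)[C@@](CC=C(C)C)(C[C@H](CC=C)C1(C)C)C2=O
F4 | step 6 | 3,3-bis(3-methylbut-2-en-1-yl)furan-2,4(3H,5H)-dione | O=C1COC(=O)C1(CC=C(C)C)CC=C(C)C
F5 | step 4 | (2R)-2-methylbutanoyl chloride | CC[C@@H](C)C(=O)Cl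
F6 | step 4 | (3R)-1-diazo-3-methylpentan-2-one | CC[C@@H](C)C(=O)C=[N+]=[N-]
F7 | step 4 | (3R)-1-bromo-3-methylpentan-2-one | CC[C@@H](C)C(=O)CBr
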